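**Retrosynthetic overview**
1. Scoparone (1) already holds the whole 6,7-dimethoxycoumarin half. Only its C3–H has to be exchanged.
2. Changing C3–H to C3–Br gives scoparone 3-bromide (2), the alkenyl electrophile.
3. Umbelliferone (3) is the complete second coumarin and acts as the O-nucleophile through its 7-OH.
4. Key disconnection: the C3–O bond of the ether bridge in daphnoretin methyl ether (4), made from 2 + 3 by copper-catalysed ipso C–O coupling.
5. Ring order: no ring is formed. Both benzopyranone ring systems are bought intact and joined in the last step.

Assumption: the target SMILES contains no stereocentre, stereogenic axis or acyclic double bond, so 4 is achiral and no enantiomer has to be selected.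

**Step 1**
Reactants: 1 scoparone (6,7-dimethoxy-2H-chromen-2-one)
Product: 2 scoparone 3-bromide (3-bromo-6,7-dimethoxy-2H-chromen-2-one)
Conditions: Br2 (1.05 equiv), NaOAc (1.5 equiv), AcOH, rt, 3 h
Reagents that add atoms: bromine, BrBr
Why: Electrophilic bromination (vinylogous electrophilic aromatic substitution by addition–elimination), a standard reaction of 7-alkoxycoumarins: C3 is the vinylogous para position of the 7-methoxy group, so bromine attacks there to give a C4 benzylic cation stabilised by that group, acetate then removes H-3, C6 is blocked, C5 and C8 are each activated by only one ortho oxygen, and no stereocentre is formed.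

**Step 2**
Reactants: 2 scoparone 3-bromide; 3 umbelliferone (7-hydroxy-2H-chromen-2-one)
Product: 4 daphnoretin methyl ether (6,7-dimethoxy-3-[(2-oxo-2H-chromen-7-yl)oxy]-2H-chromen-2-one)
Conditions: 3 (1.3 equiv), CuI (10 mol %), N,N'-bis(biphenyl-2-yl)oxalamide (10 mol %), K3PO4 (2.0 equiv), 4 Å MS, dry degassed DMF, 90 °C, Ar, 16 h
Reagents that add atoms: none
Why: Proposed new method: ipso-selective copper-catalysed C(sp2)–O coupling of a 3-bromocoumarin (an α-bromo-α,β-unsaturated lactone) with a hydroxycoumarin, a pairing not yet demonstrated because 3-halocoumarins usually react with heteroatom nucleophiles and base by conjugate addition at C4 (cine substitution) or by ring contraction; here K3PO4 converts 3 (pKa about 7.8) into its aryloxide, the dianionic oxalamide makes the monovalent copper aryloxide electron-rich enough to add oxidatively into the carbonyl-activated C3–Br bond, and reductive elimination from the trivalent alkenylcopper aryloxide forms the C3–O bond at the carbon that carried bromine, while the 7-methoxy group (push–pull donor that lowers the electrophilicity of C4), the weakly nucleophilic aryloxide and the hydroxide-free medium hold back oxa-Michael addition and lactone opening; closest known reaction type: Ullmann-type coupling of aryl and simple alkenyl halides with phenols; no stereocentre is formed.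

**Compound list**
1 | scoparone (6,7-dimethoxy-2H-chromen-2-one) | COc1cc2ccc(=O)oc2cc1OC | starting material
2 | scoparone 3-bromide (3-bromo-6,7-dimethoxy-2H-chromen-2-one) | COc1cc2cc(Br)c(=O)oc2cc1OC | intermediate
3 | umbelliferone (7-hydroxy-2H-chromen-2-one) | Oc1ccc2ccc(=O)oc2c1 | starting material
4 | daphnoretin methyl ether (6,7-dimethoxy-3-[(2-oxo-2H-chromen-7-yl)oxy]-2H-chromen-2-one) | COc1cc2cc(Oc3ccc4ccc(=O)oc4c3)c(=O)oc2cc1OC | target
5 | 2-hydroxy-4,5-dimethoxybenzaldehyde | COc1cc(O)c(C=O)cc1OC | starting material (used only in the fallbacks)

**Total step count:** 2
**Longest linear sequence:** 2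

**Steps most likely to fail** (the route has only two steps, so both are ranked and there is no third)

1. Step 2, the proposed new step.
   - Risks:
     - Oxidative addition may be slow because the aryloxide of 3 is a poor donor.
     - Base-mediated oxa-Michael addition and HBr loss would give the 4-aryloxy isomer. It is recognised by an H-3 singlet near 5.5 ppm in place of the H-4 singlet near 7.5–7.9 ppm.
     - Protodebromination would return 1.
     - Traces of hydroxide could open the lactone and cause ring contraction to a benzofuran-2-carboxylate.
   - Fallback (known chemistry): it sets out from 3 and comes back to the route at 4. Williamson alkylation of 3 with ethyl bromoacetate (K2CO3, acetone, reflux) gives ethyl 2-[(2-oxo-2H-chromen-7-yl)oxy]acetate F1. Acid hydrolysis (6 M HCl, 1,4-dioxane, reflux) keeps the lactone closed and gives 2-[(2-oxo-2H-chromen-7-yl)oxy]acetic acid F2. Perkin–Oglialoro condensation of F2 with commercial 2-hydroxy-4,5-dimethoxybenzaldehyde 5 (Ac2O, NaOAc, 140 °C) builds the C3=C4 bond and the lactone of the dimethoxycoumarin around the ether oxygen already in place, and delivers 4. This is the classical entry to 3-aryloxycoumarins. It takes three steps and uses neither 1 nor 2.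

2. Step 1.
   - Risks: competing ring bromination at C8 or C5, over-bromination to a 3,8-dibromide, and difficult separation of these poorly soluble solids.
   - Fallback: it sets out from 5 and comes back to the route at 2. Knoevenagel condensation–lactonisation of 5 with Meldrum's acid (cat. piperidinium acetate, EtOH, reflux) gives 6,7-dimethoxy-2-oxo-2H-chromene-3-carboxylic acid F3, in which the carboxyl group marks C3. Hunsdiecker-type bromodecarboxylation (NBS, cat. LiOAc, MeCN–H2O, 40 °C) attacks the ipso carbon, forms the same 7-methoxy-stabilised C4 cation and loses CO2 to give 2. The regiochemistry is therefore fixed by ring construction rather than by the selectivity of a C–H bromination.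

**Further compounds**
F1 | step 2 | ethyl 2-[(2-oxo-2H-chromen-7-yl)oxy]acetate | CCOC(=O)COc1ccc2ccc(=O)oc2c1
F2 | step 2 | 2-[(2-oxo-2H-chromen-7-yl)oxy]acetic acid | OC(=O)COc1ccc2ccc(=O)oc2c1
F3 | step 1 | 6,7-dimethoxy-2-oxo-2H-chromene-3-carboxylic acid | COc1cc2cc(C(=O)O)c(=O)oc2cc1OC
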